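The constants of the north run can be read at one charge of free catalyst, 0.75 mol%, while the flask holds 0.5 mol%, so the readings cannot give the order directly. The question can be turned round instead: what would have to be true for the marked conversion to lie out of reach?

| flask | left-handed substrate | right-handed substrate | reagent | free catalyst | remark |
|---|---|---|---|---|---|
| north | 0.83 M | 0.83 M | 1.1 equiv | 0.75 mol% | run made earlier |
| flask | 0.83 M | 0.83 M | 1.10 equiv | 0.5 mol% |  |

- north (time / s: left-handed product / %, left-handed substrate / %): 10.0: 4.1, 46.9; 25.0: 8.0, 40.9; 40.0: 13.2, 35.9; 60.0: 18.4, 31.5; 90.0: 21.4, 27.0; 120: 24.0, 26.4

(readings scatter by 0.5 percentage points)

- apparent order in free catalyst when 50 % of the left-handed substrate and right-handed substrate together are converted (percent change of the rate of making left-handed product for one percent more free catalyst charged)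

- free catalyst is single-handed; left-handed substrate and right-handed substrate are mirror images of each other, charged as a racemate, each of them at the stated concentration
- no earlier run changes the charge of free catalyst; that part of a forecast is a guess

My own reckoning assumes that each turn of either substrate takes one reagent, which the readings do not show. Both substrates are charged equally, so reagent as a fraction of both together is its equivalents divided by two, 55.0 %, the reagent ceiling: the conversion at which the limiting reagent is used up. In the north run, left-handed product levels near 24.0 %, which would leave 31 percentage points for the right-handed substrate. The marked conversion would be out of reach with a ceiling below 50 %, but the flask stands 5 points above that. There the reagent left is 9.09 % of its charge, a count in which the catalyst charge does not appear. If the split between the two substrates also stays the same, the composition at the mark is alike for both catalyst charges, and my reckoning gives an order of one plus a correction for catalyst lost on the way, whose size I cannot compute.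

The forecast commits to 1.1, within 0.7 to 2, on the ground that “less charge means a larger share is dead at a given conversion”.

The flask gives 1.1, so at the marked conversion, reached at 1.89 min, its rate follows the catalyst charge nearly in proportion.

    reagent + catalyst intermediate B → free catalyst + right-handed product (k = 4.00 /M/s)
    free catalyst + left-handed substrate ⇌ catalyst intermediate A (K = 11.0 /M, k = 10.0 /M/s)
    reagent + catalyst intermediate A → free catalyst + left-handed product (k = 14.0 /M/s)
    reagent + free catalyst → spent catalyst B (k = 0.00780 /M/s)
    free catalyst + right-handed substrate ⇌ catalyst intermediate B (K = 14.0 /M, k = 47.0 /M/s)
    2 free catalyst → spent catalyst A (k = 0.560 /M/s)

With reagent as charged, catalyst intermediate B goes on to right-handed product at 220 /min, faster than free catalyst goes to spent catalyst B at 0.43 /min, and at 20.0 min the flask holds 55.0 % of the two products, equal to the reagent ceiling of 55.0 %, with reagent at 0 %. At 2.00 min, just past the marked conversion, reagent in the flask is down to 7.94 % of its charge, and the two spent forms together hold 5.82 % of the catalyst charged.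

(Readings and results come from a simulation with made-up constants; noise was put on by code.)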